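Readings and results stem from a simulated flask on assumed constants.

**The chain.** The starting material is consumed by a chain. The initiator gives initiating radicals, and these start first chain carrier. First chain carrier turns partner into target and becomes second chain carrier, which takes starting material, frees released group and returns first chain carrier. Beside the chain, pairs of starting material join into self-condensation product.

| flask | starting material | partner | initiator | remark | time |
|---|---|---|---|---|---|
| dawn | 0.0080 M | 0.24 M | 5.5 mM | run made earlier |  |
| dusk | 0.0080 M | 0.24 M | 16 mM | run made earlier |  |
| green | 0.0080 M | 0.240 M | 8.2 mM |  | 15 min |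
| ochre | 0.020 M | 0.240 M | 8.2 mM |  | 15 min |
| amber | 0.060 M | 0.240 M | 8.2 mM |  | 15 min |
| grey | 0.20 M | 0.240 M | 8.2 mM |  | 15 min |
| blue | 0.60 M | 0.240 M | 8.2 mM |  | 15 min |

| run | time / min | target / % | starting material / % |
|---|---|---|---|
| dawn | 0.250 | 7 | 98 |
| dawn | 0.417 | 5 | 95 |
| dawn | 0.667 | 9 | 94 |
| dawn | 1.00 | 12 | 85 |
| dawn | 2.00 | 21 | 82 |
| dawn | 3.00 | 28 | 71 |
| dusk | 0.250 | 3 | 90 |
| dusk | 0.417 | 8 | 93 |
| dusk | 0.667 | 11 | 86 |
| dusk | 1.00 | 16 | 83 |
| dusk | 2.00 | 36 | 67 |
| dusk | 3.00 | 44 | 53 |

(readings scatter by 2 percentage points)

- percent here means starting material units held: one ended chains B or self-condensation product counts as two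
- the analysis behind the earlier runs scatters by 2 percentage points, standard deviation
- steps that have been proposed: partner + first chain carrier <-> target + second chain carrier; starting material + second chain carrier -> released group + first chain carrier; 2 starting material -> self-condensation product; 2 second chain carrier -> ended chains A; 2 first chain carrier -> ended chains B; starting material + initiating radical -> capped initiator + first chain carrier; initiator -> 2 initiating radical
- "hardly changes" means that all values lie within two and a half points (for a concentration: within two and a half percent of the largest)

- amount of target at the end, in percent of the starting material charged for green, ochre, amber, grey, blue, in this order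
- the shape of the row from first to last (rises, then falls / hardly changes / falls all the way / rises all the way / falls, then rises)

**Chain half-life.** At 3.00 min, dawn keeps 71 % of its starting material and dusk 53 %, read as pseudo-first-order losses of 0.114 min⁻¹ and 0.212 min⁻¹. Their ratio, 1.86, lies near the root of the initiator ratio, 1.71. Each loss is therefore scaled by that root to the initiator of green, and the mean is 0.145 min⁻¹. The time in which the chain halves the starting material, the chain half-life, is then 4.77 min, and 15 min holds 3.15 of them.

**Extreme versions.** In a chain-only version, the half-life does not depend on the charge, so 11.3 % of the starting material stays and target reaches 88.7 % at each charge. In a partner-bound version, blue charges more starting material than partner, so partner is the limiting reagent and target stops at 40.0 % of the charge.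

**Between them.** The first half-life of starting material by self-condensation shortens in proportion to the charge, while the chain half-life is taken as fixed. The constant of that step cannot be read: target plus starting material sums to 99.0 % in dawn and 97.0 % in dusk, within the scatter. This reckoning therefore puts green just under 88.7 %, lowers the row at each step of charge, and puts blue under 40.0 %.

**The forecast.** It gives 80 %, 82 %, 79 %, 62 % and 27 %, a row that rises, then falls, on the ground that “capping by initiating radicals costs a few percent” in green. It differs from the reckoning above at the head of the row, where it sets green below ochre.

**The result.** The flasks give 88.0 %, 82.6 %, 72.3 %, 48.9 % and 24.3 %, a row that falls all the way. Starting material left at 15.0 min is 9.43 % in green and 10.7 % in amber, against the 11.3 % counted.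

    partner + first chain carrier ⇌ target + second chain carrier (K = 0.730, k = 2.80 × 10⁵ M⁻¹ s⁻¹)
    starting material + second chain carrier → released group + first chain carrier (k = 4.70 × 10⁵ M⁻¹ min⁻¹)
    2 starting material → self-condensation product (k = 0.480 M⁻¹ min⁻¹)
    2 second chain carrier → ended chains A (k = 4.90 × 10⁶ M⁻¹ s⁻¹)
    2 first chain carrier → ended chains B (k = 1.40 × 10⁷ M⁻¹ s⁻¹)
    starting material + initiating radical → capped initiator + first chain carrier (k = 4.20 × 10⁵ M⁻¹ s⁻¹)
    initiator → 2 initiating radical (k = 0.00290 min⁻¹)

**Half-lives compared.** In green, the first half-life by self-condensation, 130 min, is far longer than the chain half-life of 4.77 min, and self-condensation product holds 2.56 %. In grey the first half-life by self-condensation is 5.21 min, just 1.09 times that counted chain half-life, and target at 48.9 % stands beside self-condensation product at 40.8 %.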